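(The runs were generated by integration for an exercise, noise included.)

The ratio to look at first is nucleophile charged per solid electrophile charged, 1.10 equiv on the recipes below.

| flask | solid electrophile | nucleophile | remark | time |
|---|---|---|---|---|
| violet | 0.075 M | 1.1 equiv | run made earlier |  |
| teal | 0.23 M | 1.1 equiv | run made earlier |  |
| green | 0.51 M | 1.1 equiv | run made earlier |  |
| Monday's | 0.080 M | 1.10 equiv |  | 50 min |
| Sunday's | 0.15 M | 1.10 equiv |  | 50 min |
| Saturday's | 0.30 M | 1.10 equiv |  | 50 min |
| Wednesday's | 0.60 M | 1.10 equiv |  | 50 min |

| violet: time / min | violet: target / % | teal: time / min | teal: target / % | green: time / min | green: target / % |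
|---|---|---|---|---|---|
| 6.00 | 44 | 4.00 | 27 | 12.0 | 44 |
| 20.0 | 59 | 10.0 | 49 | 25.0 | 55 |
| 30.0 | 60 | 20.0 | 55 | 40.0 | 58 |
| 50.0 | 62 | 50.0 | 60 | 50.0 | 60 |

(each reading ± 1.5 percentage points)

- as a solid, counted per litre of solution: solid electrophile
- steps that have been proposed: solid electrophile <-> electrophile; nucleophile + acid set free <-> protonated nucleophile; electrophile + nucleophile -> acid set free + target
- at the start none of the solid electrophile is in solution
- "hardly changes" means that all values lie within two and a half points (for a concentration: within two and a half percent of the largest)

- [target] at the end for Monday's, Sunday's, Saturday's, Wednesday's, in this order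
- the course of these numbers from the first flask to the last (rises, then falls / falls, then rises / rises all the way / hardly changes / falls all the way)

We count what is left of the nucleophile, not what is made. Each target uses one nucleophile, and the acid set free with it can park a second one as protonated nucleophile. If parking is complete, the nucleophile is spent when the yield reaches 55.0 %. We call this half of the equivalents the stall yield; in this count the nucleophile, though charged in excess, is the limiting reagent.

Applied honestly, the rule lands close but low. At 50 min the violet, teal and green runs read 62 %, 60 % and 60 %, so the green run stands 5 percentage points above the stall yield, with a scatter of 1.5 points. The same count says what such an excess means: with the nucleophile still free neglected, twice the excess, taken on the charge, stands as unparked acid set free.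

The rule also stops working if a flask has not reached its stall by the asked time. The green run, the most heavily loaded of the earlier runs, read 55 % at 25.0 min. Wednesday's loading is 1.18 times the green one, and scaled in proportion, as an estimate, that time reckons to 29.4 min, shorter than 50 min. So we keep the rule, which gives 0.0440 M for Monday's flask and 0.330 M for Wednesday's, and we expect the yields of these flasks above the stall yield by about the 5 points of the green run.

The forecast, higher than our rule, gives 0.049 M, 0.091 M, 0.18 M and 0.355 M, and the course rises all the way, holding that “Concentration of target therefore scales almost linearly with loading”.

The flasks give 0.0484 M, 0.0889 M, 0.174 M and 0.341 M, and the course rises all the way.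

    solid electrophile ⇌ electrophile, rate k1*(cs1 - [electrophile]) while solid is left; crystals form when [electrophile] > cs1 (solubility = 38.0 mM, k = 0.0154 /s)
    nucleophile + acid set free ⇌ protonated nucleophile, settled at all times (K = 9710 /M)
    electrophile + nucleophile → acid set free + target (k = 0.0803 /M/s)

Wednesday's flask holds 55.0 % target at 25.0 min and 56.8 % at 50.0 min. Monday's flask, at 60.6 % target, stands 5.6 points above the stall yield of 55.0 %; twice that on its charge is 0.00890 M, and it holds 0.00933 M acid set free. Wednesday's excess, reckoned the same way, is 0.0219 M, and that flask holds 0.0233 M.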